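C2–O1 is never cut. The retrosynthesis cuts the aryl ether bond O1–C8a of the dihydropyran ring first and the benzylic bond C4–C4a second.
Enabling feature: on the benzene ring, C8a (bearing O1) lies para to C6 (bearing OH), a hydroquinone monoether pattern. Two-electron oxidation therefore makes C8a electrophilic, and the C2 oxygen, held through C3–C4 on the neighbouring C4a, reaches it through a six-membered ring.
C4, C3, C2, the 2-methyl group and the C41 side chain together form an all-E nonaprenyl skeleton, so the chain comes whole from solanesol and the arene from 2,3-dimethylhydroquinone.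
Forward: solanesol becomes a tertiary vinyl carbinol and is joined to a bromoarene at C4–C4a by hydroboration/B-alkyl Suzuki coupling. The pyran ring closes last at O1–C8a on a dearomatised ring, and reduction then restores the benzene ring.
Stereochemistry: C2 (R) is set as C3 of solanesol by Sharpless epoxidation with a D-(−)-tartrate and keeps its C–O bond to the end. The eight E alkenes are bought, and C8a of the ketal is transient.

Key step: step 10

Remark: commercial solanesol is taken to be the all-E isomer. R41 stands for (3E,7E,11E,15E,19E,23E,27E)-4,8,12,16,20,24,28,32-octamethyltritriaconta-3,7,11,15,19,23,27,31-octaen-1-yl. Open-chain compounds carry solanesol numbering and ring compounds carry chroman numbering.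

Step 1
Reactants: 1 solanesol (all-E nonaprenol, R41–C(CH3)=CH–CH2OH)
Product: 2 (2R,3R)-2,3-epoxysolanesol
Conditions: Ti(OiPr)4 (10 mol %), D-(−)-diethyl tartrate (12 mol %), t-BuOOH (decane solution, 1.5 equiv), 4 Å MS, CH2Cl2, −20 °C
Reagents that add atoms: tert-butyl hydroperoxide, CC(C)(C)OO
Why: Katsuki–Sharpless asymmetric epoxidation, in which the titanium–tartrate complex binds the substrate through its hydroxyl so that of nine alkenes only C2=C3 is oxidised, and the D-(−)-tartrate directs oxygen to the face of the E alkene that gives the (2R,3R)-epoxide, fixing the C3–O bond that later becomes C2–O1 of the chroman.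

Step 2
Reactants: 2 (2R,3R)-2,3-epoxysolanesol
Product: 3 (2S,3R)-2,3-epoxysolanesyl iodide (same spatial arrangement as 2, CH2I in place of CH2OH)
Conditions: PPh3, I2, imidazole (pre-mixed), THF, 0 °C, dark
Reagents that add atoms: iodine, II
Why: Garegg–Samuelsson (Appel-type) iodination replaces the activated primary hydroxyl by SN2 attack of iodide at C1 under imidazole buffering that leaves the trisubstituted epoxide, both stereocentres and the polyene alone (the C2 descriptor becomes S only because CH2I outranks C3).

Step 3
Reactants: 3 (2S,3R)-2,3-epoxysolanesyl iodide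
Product: 4 (3R)-tertiary vinyl carbinol R41–C(CH3)(OH)–CH=CH2 [(3R,6E,10E,14E,18E,22E,26E,30E)-3,7,11,15,19,23,27,31,35-nonamethylhexatriaconta-1,6,10,14,18,22,26,30,34-nonaen-3-ol]
Conditions: activated Zn dust, THF–EtOH 1:1, 65 °C
Reagents that add atoms: none
Why: Zinc inserts into the C1–I bond and the β-oxido organozinc fragments (Boord-type reductive elimination of a 2,3-epoxy iodide), breaking C2–O and forming C1=C2 while the C3–O bond and hence the R configuration are kept, under neutral conditions that a linalool-type alcohol tolerates.

Step 4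
Reactants: 4 (3R)-tertiary vinyl carbinol
Product: 5 (3R)-triethylsilyl ether R41–C(CH3)(OSiEt3)–CH=CH2
Conditions: TESOTf, 2,6-lutidine, CH2Cl2, −78 → 0 °C
Reagents that add atoms: triethylsilyl trifluoromethanesulfonate, CC[Si](CC)(CC)OS(=O)(=O)C(F)(F)F
Why: O-silylation of a hindered tertiary alcohol with a silyl triflate and a non-nucleophilic pyridine base is standard, does not touch the stereocentre, and removes the O–H that would otherwise consume 9-BBN and chelate boron in step 8.

Step 5
Reactants: 6 2,3-dimethylhydroquinone
Product: 7 4-methoxy-2,3-dimethylphenol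
Conditions: MeI (0.95 equiv), K2CO3, acetone, reflux, Ar
Reagents that add atoms: iodomethane, CI
Why: Williamson ether synthesis on a C2-symmetric hydroquinone can give only one monoether, a slight deficit of iodomethane holds back the diether, and unreacted 6 and any diether are easily separated by their different acidity and polarity.

Step 6
Reactants: 7 4-methoxy-2,3-dimethylphenol
Product: 8 4-methoxy-2,3-dimethylphenyl pivalate
Conditions: PivCl, Et3N, DMAP (cat.), CH2Cl2, 0 °C → rt
Reagents that add atoms: pivaloyl chloride, CC(C)(C)C(=O)Cl
Why: DMAP-catalysed acylation of the remaining phenol gives a hindered ester that survives the later basic coupling and weakens the donor strength of that oxygen for the bromination.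

Step 7
Reactants: 8 4-methoxy-2,3-dimethylphenyl pivalate
Product: 9 5-bromo-4-methoxy-2,3-dimethylphenyl pivalate
Conditions: NBS, MeCN, 0 °C → rt, dark
Reagents that add atoms: N-bromosuccinimide, O=C1CCC(=O)N1Br
Why: Electrophilic aromatic bromination in a polar solvent is steered by the strongest donor, the methoxy group, whose para position is blocked and whose only free ortho position is C5, whereas C6 lies next to the weakly donating acyloxy group.

Step 8
Reactants: 5 (3R)-triethylsilyl ether of the vinyl carbinol; 9 5-bromo-4-methoxy-2,3-dimethylphenyl pivalate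
Product: 11 (3R)-Ar–CH2CH2–C(CH3)(OSiEt3)–R41 in which Ar is 2-methoxy-3,4-dimethyl-5-(pivaloyloxy)phenyl, via B-alkyl-9-BBN adduct 10 (not isolated)
Conditions: 9-BBN-H (1.3 equiv), THF, 0 °C → 40 °C; then 9, Pd(OAc)2 (5 mol %), SPhos (10 mol %), 3 M aq K3PO4, THF, 60 °C, degassed
Reagents that add atoms: 9-borabicyclo[3.3.1]nonane, B1C2CCCC1CCC2 (its boron framework is present in 10 only; in 11 it leaves nothing but hydrogen)
Why: 9-BBN adds anti-Markovnikov to a monosubstituted alkene far faster than to trisubstituted alkenes, and the primary B-alkyl borane then undergoes B-alkyl Suzuki–Miyaura coupling, in which an electron-rich biaryl phosphine helps oxidative addition into the electron-rich ortho-substituted C–Br bond and phosphate base spares the pivalate, forming C4–C4a without touching the stereocentre.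

Step 9
Reactants: 11 silyl-protected coupled pivalate
Product: 13 (3R)-Ar'–CH2CH2–C(CH3)(OH)–R41 in which Ar' is 5-hydroxy-2-methoxy-3,4-dimethylphenyl, via carbinol pivalate 12 (not isolated)
Conditions: TBAF, THF, 0 °C → rt; then NaOMe, MeOH, rt → 40 °C, Ar; AcOH quench
Reagents that add atoms: none
Why: Fluoride-induced desilylation followed in the same flask by methoxide transesterification of the aryl ester are standard deprotections that affect neither the polyene nor the carbinol C–O bond, and the order in which the two groups fall is immaterial because both paths converge on 13.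

Step 10
Reactants: 13 p-methoxyphenol bearing the tethered (R)-tertiary carbinol
Product: 14 (2R,8aRS)-8a-methoxy-2,7,8-trimethyl-2-R41-2,3,4,8a-tetrahydro-6H-chromen-6-one (fused mixed quinone monoketal, C8a epimers not separated)
Conditions: PhI(OAc)2 (1.05 equiv), powdered K2CO3, 4 Å MS, CH2Cl2 (0.01 M), −20 → 0 °C, Ar, dark
Reagents that add atoms: none
Why: The phenol exchanges an acetate on iodine(III) and loses iodobenzene in a two-electron oxidation, and the resulting phenoxenium ion is carried mainly by its para-methoxy resonance form, an O-methyl oxocarbenium ion centred on C8a. The tertiary hydroxyl tethered through C3–C4 to C4a adds to C8a, so the O1–C8a bond forms and the dihydropyran ring closes in a 6-exo-trig mode (the C8a=O+Me π bond lies outside the new ring), giving the fused cyclohexadienone ketal. The closest known reaction type is the iodine(III)-mediated oxidative dearomatisation of p-alkoxyphenols to quinone monoketals by inter- or intramolecular alcohol capture, and the product belongs to the 8a-alkoxychromanone class known from vitamin E oxidation chemistry. C8a is the only new stereocentre, the remote C2 centre should control it weakly, and both epimers are carried on because C8a becomes planar again in step 11, while C2 keeps its C–O bond and so its R configuration. The step needs oxidation of the arene in preference to eight isolated trisubstituted alkenes, which the much lower oxidation potential of the p-methoxyphenol and the inertness of unactivated PhI(OAc)2 towards simple alkenes secure. It also needs capture at C8a by the hydroxyl rather than by acetate, water or an alkene, which the six-membered intramolecular delivery secures, supported by dilution, sieves and a carbonate buffer that releases no water.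

Step 11
Reactants: 14 8a-methoxy dienone ketal (both C8a epimers)
Product: 15 plastochromanol 8, (2R)-2,7,8-trimethyl-2-R41-3,4-dihydro-2H-chromen-6-ol
Conditions: L-ascorbic acid (5 equiv), AcOH, THF–EtOH (degassed), rt, Ar
Reagents that add atoms: none
Why: This is the reductive aromatisation known for 8a-alkoxytocopherones, in which weak acid ionises the pseudo-axial exocyclic methoxy group (best aligned with the dienone π system and with a lone pair on O1), the chromanoxylium ion takes up two electrons and a proton from ascorbic acid, both C8a epimers converge as C8a becomes planar, and the C2–O1 bond is never broken.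

Compound list
1 | solanesol (all-E nonaprenol) | CC(C)=CCC/C(C)=C/CC/C(C)=C/CC/C(C)=C/CC/C(C)=C/CC/C(C)=C/CC/C(C)=C/CC/C(C)=C/CC/C(C)=C/CO | starting material
2 | (2R,3R)-2,3-epoxysolanesol | CC(C)=CCC/C(C)=C/CC/C(C)=C/CC/C(C)=C/CC/C(C)=C/CC/C(C)=C/CC/C(C)=C/CC/C(C)=C/CC[C@@]1(C)O[C@@H]1CO | intermediate
3 | (2S,3R)-2,3-epoxysolanesyl iodide | CC(C)=CCC/C(C)=C/CC/C(C)=C/CC/C(C)=C/CC/C(C)=C/CC/C(C)=C/CC/C(C)=C/CC/C(C)=C/CC[C@@]1(C)O[C@@H]1CI | intermediate
4 | (3R)-tertiary vinyl carbinol R41–C(CH3)(OH)–CH=CH2 | CC(C)=CCC/C(C)=C/CC/C(C)=C/CC/C(C)=C/CC/C(C)=C/CC/C(C)=C/CC/C(C)=C/CC/C(C)=C/CC[C@](O)(C)C=C | intermediate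
5 | (3R)-triethylsilyl ether of 4 | CC(C)=CCC/C(C)=C/CC/C(C)=C/CC/C(C)=C/CC/C(C)=C/CC/C(C)=C/CC/C(C)=C/CC/C(C)=C/CC[C@](O[Si](CC)(CC)CC)(C)C=C | intermediate
6 | 2,3-dimethylhydroquinone | Cc1c(C)c(O)ccc1O | starting material
7 | 4-methoxy-2,3-dimethylphenol | COc1ccc(O)c(C)c1C | intermediate
8 | 4-methoxy-2,3-dimethylphenyl pivalate | COc1ccc(OC(=O)C(C)(C)C)c(C)c1C | intermediate
9 | 5-bromo-4-methoxy-2,3-dimethylphenyl pivalate | COc1c(Br)cc(OC(=O)C(C)(C)C)c(C)c1C | intermediate
10 | B-alkyl-9-BBN adduct of 5 (spatial arrangement unchanged; descriptor formally S because boron ranks below carbon) | CC(C)=CCC/C(C)=C/CC/C(C)=C/CC/C(C)=C/CC/C(C)=C/CC/C(C)=C/CC/C(C)=C/CC/C(C)=C/CC[C@](O[Si](CC)(CC)CC)(C)CCB1C2CCCC1CCC2 | intermediate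
11 | (3R)-silyl-protected aryl-tethered carbinol pivalate | CC(C)=CCC/C(C)=C/CC/C(C)=C/CC/C(C)=C/CC/C(C)=C/CC/C(C)=C/CC/C(C)=C/CC/C(C)=C/CC[C@](O[Si](CC)(CC)CC)(C)CCc1cc(OC(=O)C(C)(C)C)c(C)c(C)c1OC | intermediate
12 | (3R)-aryl-tethered tertiary carbinol pivalate | CC(C)=CCC/C(C)=C/CC/C(C)=C/CC/C(C)=C/CC/C(C)=C/CC/C(C)=C/CC/C(C)=C/CC/C(C)=C/CC[C@](O)(C)CCc1cc(OC(=O)C(C)(C)C)c(C)c(C)c1OC | intermediate
13 | (3R)-p-methoxyphenol tertiary carbinol | CC(C)=CCC/C(C)=C/CC/C(C)=C/CC/C(C)=C/CC/C(C)=C/CC/C(C)=C/CC/C(C)=C/CC/C(C)=C/CC[C@](O)(C)CCc1cc(O)c(C)c(C)c1OC | intermediate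
14 | (2R,8aRS)-8a-methoxy-2,7,8-trimethyl-2-R41-2,3,4,8a-tetrahydro-6H-chromen-6-one | CC(C)=CCC/C(C)=C/CC/C(C)=C/CC/C(C)=C/CC/C(C)=C/CC/C(C)=C/CC/C(C)=C/CC/C(C)=C/CC[C@]1(C)CCC2=CC(=O)C(C)=C(C)C2(OC)O1 | intermediate
15 | plastochromanol 8, (2R) | CC(C)=CCC/C(C)=C/CC/C(C)=C/CC/C(C)=C/CC/C(C)=C/CC/C(C)=C/CC/C(C)=C/CC/C(C)=C/CC[C@]1(C)CCc2cc(O)c(C)c(C)c2O1 | target

Total step count: 11. Longest linear sequence: 8 steps from solanesol (steps 1–4 and 8–11). The arene branch has 3 steps (5–7).

Steps most likely to fail

Step 10.
- **Risk:** The oxidised ring may be captured by acetate or adventitious water instead of by the hindered tertiary hydroxyl, with collapse to the quinone oxidation level. Ligand exchange at iodine may also be sluggish in the non-polar solvent that the lipophilic substrate demands.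
- **Fallback:** Oxidation and ring closure are separated, setting out from 13. PhI(OAc)2 in MeOH–THF at 0 °C, the standard solvent-capture route to quinone dimethyl monoketals, should give the open-chain 4,4-dimethoxycyclohexa-2,5-dienone F1, which still carries the free tertiary carbinol. Catalytic PPTS with molecular sieves in CH2Cl2 then exchanges one methoxy group for the tethered hydroxyl. This is an intramolecular transketalisation driven by removal of methanol. It forms the same O1–C8a bond and the same ring, and the route is rejoined at 14.

Step 11.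
- **Risk:** The endocyclic C8a–O1 bond may be cleaved in competition with the exocyclic C8a–OMe bond. That ring opening only leads back to the level of 13, which can be resubmitted. The cation may also be hydrolysed by traces of water before the polar reductant meets the very lipophilic substrate.
- **Fallback:** The cationic manifold is left altogether, setting out from 14. SmI2 (2.2 equiv) with t-BuOH in THF at −78 °C transfers an electron to the dienone, and the ketyl expels an alkoxide from the vinylogous α-position. This is the known samarium-mediated cleavage of α-alkoxy ketones. Under these anionic, acid-free and water-free conditions methoxide is the better leaving group than a tertiary alkoxide and is also the better aligned one. A second electron and protonation give the phenol, so the route is rejoined directly at 15. No compound beyond the list arises (F0).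

Step 8.
- **Risk:** The trisubstituted alkenes may be hydroborated competitively if the neopentyl-type vinyl group reacts slowly. Oxidative addition into the electron-rich ortho-methoxy C–Br bond may be slow. The alkyl group may be lost through protodeboronation or β-hydride elimination.
- **Fallback:** Both the hydroboration and the boron transmetalation are avoided, setting out from 2.
  - Hydroxyl-directed hydride opening of the epoxide at C2 with Red-Al in THF should give the (3R)-1,3-diol F2 with the C3–O bond intact.
  - Appel-type iodination (PPh3, I2, imidazole) of the primary hydroxyl alone gives the hydroxy iodide F3.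
  - Silylation as in step 4 gives the silyl-protected iodide F4.
  - LiCl-assisted zinc insertion gives the primary alkylzinc iodide F5.
  - Negishi coupling of F5 with 9 (Pd(OAc)2/SPhos, THF) rejoins the route at 11.

Further compounds
F1 | step 10 | 4,4-dimethoxy-2,3-dimethyl-5-[CH2CH2–C(CH3)(OH)–R41, (R)]cyclohexa-2,5-dien-1-one | CC(C)=CCC/C(C)=C/CC/C(C)=C/CC/C(C)=C/CC/C(C)=C/CC/C(C)=C/CC/C(C)=C/CC/C(C)=C/CC[C@](O)(C)CCC1=CC(=O)C(C)=C(C)C1(OC)OC
F0 | step 11 | none | none
F2 | step 8 | (3R)-1,3-diol R41–C(CH3)(OH)–CH2CH2OH | CC(C)=CCC/C(C)=C/CC/C(C)=C/CC/C(C)=C/CC/C(C)=C/CC/C(C)=C/CC/C(C)=C/CC/C(C)=C/CC[C@](O)(C)CCO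
F3 | step 8 | (3R)-hydroxy iodide R41–C(CH3)(OH)–CH2CH2I | CC(C)=CCC/C(C)=C/CC/C(C)=C/CC/C(C)=C/CC/C(C)=C/CC/C(C)=C/CC/C(C)=C/CC/C(C)=C/CC[C@](O)(C)CCI
F4 | step 8 | (3R)-triethylsilyl ether of F3 | CC(C)=CCC/C(C)=C/CC/C(C)=C/CC/C(C)=C/CC/C(C)=C/CC/C(C)=C/CC/C(C)=C/CC/C(C)=C/CC[C@](O[Si](CC)(CC)CC)(C)CCI
F5 | step 8 | (3R)-alkylzinc iodide from F4 | CC(C)=CCC/C(C)=C/CC/C(C)=C/CC/C(C)=C/CC/C(C)=C/CC/C(C)=C/CC/C(C)=C/CC/C(C)=C/CC[C@](O[Si](CC)(CC)CC)(C)CC[Zn]I
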